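**Plan**

1. Numbering (clerodane): ring A = C1–C5 and C10; ring B = C5–C10; side chain C11–C15 with C16 on C13; C17 on C8; C18 = exocyclic CH2 on C4; C19 on C5; C20 on C9; β is the face of C19.
2. Retrosynthetic cuts, in order: C3 oxidation level (diosphenol from the 2-ketone); O7 acetyl; C13–C16 and C13=C14; C1–C10 together with C9–C11; C2–C3; C9–C20; C4–C5; C5=C10; C9–C10; C7–C8.
3. Forward: a syn-aldol gives the acyclic C5–C9 chain; ring B is closed by metathesis as an enone; cuprate addition sets C5 and keeps the enolate as the C9 triflate; methylation and acylation give the C9(Me)=C10 alkene carrying a bromoacetonyl arm; one radical step closes ring A and attaches C11–C13; the side chain, the acetate and the diosphenol follow.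
4. Enabling feature: C10 is a methine between the quaternary carbons C5 and C9. With a C9(Me)=C10 alkene in ring B and an α-keto radical at C1 tethered through C5, one 6-exo closure makes C1–C10 (ring A, cis-decalin) and leaves a tertiary C9 radical that takes up acrolein.
5. Stereochemistry: C7 and C8 from the (R)-oxazolidinone syn-aldol; C5 by cuprate addition trans to the O7 silyl ether; C10 by the tether (cis fusion); C9 by trapping on the convex β face; C13 by the chiral copper catalyst.

Key step: step 10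

Remark: (R)-Tol-BINAP is assumed to be the ligand enantiomer that delivers methyl to the C13 Re face of the (E)-enoate (13R); if the sense proves opposite, (S)-Tol-BINAP is used and nothing else changes.

**Step 1**
Reactants: 1 3-methylbut-3-en-1-ol
Product: 2 3-methylbut-3-enal
Conditions: Dess–Martin periodinane, NaHCO3, CH2Cl2, 0 °C → rt; filtered solution used at once
Reagents that add atoms: none
Why: Dess–Martin oxidation under buffered conditions should give the β,γ-unsaturated aldehyde without migration of the double bond into conjugation.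

**Step 2**
Reactants: 2 3-methylbut-3-enal; 3 (4R)-4-benzyl-3-propanoyl-1,3-oxazolidin-2-one
Product: 5 (4R)-4-benzyl-3-[(2R,3S)-3-hydroxy-2,5-dimethylhex-5-enoyl]-1,3-oxazolidin-2-one, via dibutylboron Z-enolate 4 (not isolated)
Conditions: 3, Bu2BOTf, Et3N, CH2Cl2, 0 °C; 2, −78 → 0 °C; pH 7 buffer, MeOH, 30% H2O2
Reagents that add atoms: none
Why: Evans syn-aldol reaction, in which the Z-boron enolate reacts through a Zimmerman–Traxler chair on the face away from the benzyl group and should set C8 (R) and C7 (S) in the 2,3-syn relationship that becomes trans on ring B.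

**Step 3**
Reactants: 5 aldol adduct
Product: 6 (2R,3S)-3-hydroxy-N-methoxy-N,2,5-trimethylhex-5-enamide
Conditions: MeNH(OMe)·HCl, Me3Al, CH2Cl2, −10 °C → rt
Reagents that add atoms: N,O-dimethylhydroxylamine hydrochloride (CNOC.Cl)
Why: Weinreb amide formation by aluminium amide transamidation is assisted by the free β-hydroxyl and should release the auxiliary without epimerising C8.

**Step 4**
Reactants: 6 hydroxy Weinreb amide
Product: 7 (2R,3S)-3-[(tert-butyldimethylsilyl)oxy]-N-methoxy-N,2,5-trimethylhex-5-enamide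
Conditions: TBSOTf, 2,6-lutidine, CH2Cl2, −78 → 0 °C
Reagents that add atoms: tert-butyldimethylsilyl trifluoromethanesulfonate (CC(C)(C)[Si](C)(C)OS(=O)(=O)C(F)(F)F)
Why: Silylation of the secondary alcohol with a silyl triflate is fast and should block retro-aldol and β-elimination in the following steps.

**Step 5**
Reactants: 7 silylated Weinreb amide
Product: 8 (4R,5S)-5-[(tert-butyldimethylsilyl)oxy]-4,7-dimethylocta-1,7-dien-3-one
Conditions: CH2=CHMgBr, THF, −78 → 0 °C; inverse quench into cold 1 M HCl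
Reagents that add atoms: vinylmagnesium bromide (C=C[Mg]Br)
Why: Weinreb ketone synthesis stops at single addition through the chelated adduct, and the acidic inverse quench should prevent Michael addition of the released amine to the vinyl ketone.

**Step 6**
Reactants: 8 dienone
Product: 9 (5S,6R)-5-[(tert-butyldimethylsilyl)oxy]-3,6-dimethylcyclohex-2-en-1-one
Conditions: second-generation Grubbs catalyst RuCl2(=CHPh)(PCy3)(H2IMes) (5 mol %), CH2Cl2, 40 °C
Reagents that add atoms: none
Why: Ring-closing metathesis between the vinyl ketone and the 1,1-disubstituted alkene should close ring B as the 3-methylcyclohexenone with loss of ethene and without touching C7 or C8.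

**Step 7**
Reactants: 9 ring B enone; 10 (2-bromoprop-2-en-1-yl)trimethylsilane
Product: 13 (3S,5S,6R)-5-[(tert-butyldimethylsilyl)oxy]-3,6-dimethyl-3-[3-(trimethylsilyl)prop-1-en-2-yl]cyclohex-1-en-1-yl trifluoromethanesulfonate, via lithium divinylcuprate 11 (not isolated), via lithium enolate 12 (not isolated)
Conditions: 10, t-BuLi, Et2O, −78 °C; CuI, −78 → −40 °C; 9, Et2O/THF, −78 → −30 °C; PhNTf2, THF/DMPU, −78 °C → rt
Reagents that add atoms: N-phenylbis(trifluoromethanesulfonimide) (O=S(=O)(N(c1ccccc1)S(=O)(=O)C(F)(F)F)C(F)(F)F)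
Why: Cuprate conjugate addition followed by O-triflation of the regiodefined enolate, in which axial attack anti to the O7 silyl ether of the 5-substituted cyclohexenone should create the C5 quaternary centre with C4 trans to O7 and C19 cis to it.

**Step 8**
Reactants: 13 enol triflate
Product: 14 tert-butyldimethyl({(1S,2S,5S)-2,3,5-trimethyl-5-[3-(trimethylsilyl)prop-1-en-2-yl]cyclohex-3-en-1-yl}oxy)silane
Conditions: MeMgBr, Fe(acac)3 (5 mol %), THF/NMP, −30 °C
Reagents that add atoms: methylmagnesium bromide (C[Mg]Br)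
Why: Iron-catalysed Kumada-type coupling of an enol triflate with a methyl Grignard reagent should place C20 on C9 without moving the C9=C10 double bond or touching the allylsilane.

**Step 9**
Reactants: 14 allylsilane
Product: 15 1-bromo-4-[(1S,4S,5S)-5-[(tert-butyldimethylsilyl)oxy]-1,3,4-trimethylcyclohex-2-en-1-yl]pent-4-en-2-one
Conditions: BrCH2COBr, TiCl4, CH2Cl2, −78 °C, 15 min; NaHCO3 quench at −78 °C
Reagents that add atoms: bromoacetyl bromide (BrCC(Br)=O)
Why: Hosomi–Sakurai-type acylation of the allylsilane, in which the acylium ion attacks the terminal alkene carbon and loss of silicon re-forms the exocyclic methylene, while the far less nucleophilic trisubstituted ring alkene should not react at −78 °C.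

**Step 10**
Reactants: 15 α-bromo ketone; 16 acrolein
Product: 17 3-[(1R,2S,3S,4aS,8aR)-3-[(tert-butyldimethylsilyl)oxy]-1,2,4a-trimethyl-5-methylidene-7-oxodecahydronaphthalen-1-yl]propanal
Conditions: (Me3Si)3SiH and AIBN added over 6 h to 15 (0.02 M) and acrolein (10 equiv), PhH, 80 °C, sealed vessel
Reagents that add atoms: none
Why: Bromine abstraction gives an electrophilic α-keto radical at C1 that reacts only slowly with the electron-poor acrolein and adds 6-exo-trig to C10, the unsubstituted end of the electron-rich C9=C10 alkene, closing ring A; the nucleophilic tertiary C9 radical so formed then adds to acrolein (Giese reaction) and the α-formyl radical is reduced by the silane. The closest known reaction types are the 6-exo cyclisation of α-halo ketone radicals and radical cyclisation followed by intermolecular trapping with an electron-poor alkene. C10 is set by the tether: C1 is delivered from the face of C5 that carries C4, anti to C19, so the cis ring fusion with H10 syn to C19 should be strongly preferred. C9 is set in the cis-decalin radical, whose concave α face is shielded by the axial C4, by C1 and by C17, so acrolein should enter on the convex β face and leave C20 α, cis to C17. The step needs ring closure to outrun hydrogen transfer to the first radical, and trapping to outrun 1,5-hydrogen transfer and direct reduction of the C9 radical; slow addition of the weak donor (Me3Si)3SiH and a large excess of acrolein are meant to secure both.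

**Step 11**
Reactants: 17 keto aldehyde
Product: 18 methyl (2E)-5-[(1R,2S,3S,4aS,8aR)-3-[(tert-butyldimethylsilyl)oxy]-1,2,4a-trimethyl-5-methylidene-7-oxodecahydronaphthalen-1-yl]pent-2-enoate
Conditions: Ph3P=CHCO2Me, CH2Cl2, rt
Reagents that add atoms: methyl (triphenylphosphoranylidene)acetate (COC(=O)C=P(c1ccccc1)(c1ccccc1)c1ccccc1)
Why: Wittig olefination with the stabilised ylide should react at the aldehyde only, leave the ring ketone alone and give the (E)-enoate.

**Step 12**
Reactants: 18 (E)-enoate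
Product: 20 methyl (3R)-5-[(1R,2S,3S,4aS,8aR)-3-[(tert-butyldimethylsilyl)oxy]-1,2,4a-trimethyl-5-methylidene-7-oxodecahydronaphthalen-1-yl]-3-methylpentanoate, via lithium dienolate 19 (not isolated)
Conditions: LiHMDS (1.05 equiv), THF/t-BuOMe, −78 °C; added to CuI (5 mol %), (R)-Tol-BINAP (7.5 mol %), MeMgBr (4 equiv), t-BuOMe, −40 → −20 °C; aq. NH4Cl at −78 °C
Reagents that add atoms: methylmagnesium bromide (C[Mg]Br)
Why: Copper-catalysed asymmetric conjugate addition of a Grignard reagent to the (E)-enoate, in which the Tol-BINAP–copper complex selects the C13 face (13R) while the ring ketone is masked in the flask as dienolate 19 and returns on kinetic protonation at C3.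

**Step 13**
Reactants: 20 silyl ether
Product: 22 methyl (3R)-5-[(1R,2S,3S,4aS,8aR)-3-acetoxy-1,2,4a-trimethyl-5-methylidene-7-oxodecahydronaphthalen-1-yl]-3-methylpentanoate, via C7 alcohol 21 (not isolated)
Conditions: HF·pyridine, THF/pyridine, 0 °C → rt; then Ac2O, DMAP, rt
Reagents that add atoms: acetic anhydride (CC(=O)OC(C)=O)
Why: Fluoride cleavage of the silyl ether and DMAP-catalysed acetylation in one flask should exchange the O7 protecting group for the acetate of the target with retention at C7.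

**Step 14**
Reactants: 22 keto acetate
Product: 24 methyl (3R)-5-[(1R,2S,3S,4aS,8aR)-3-acetoxy-7-hydroxy-1,2,4a-trimethyl-5-methylidene-6-oxo-1,2,3,4,4a,5,6,8a-octahydronaphthalen-1-yl]-3-methylpentanoate, via 2,3-dione 23 (not isolated)
Conditions: SeO2 (1.3 equiv), 1,4-dioxane/H2O, 80 °C
Reagents that add atoms: selenium dioxide (O=[Se]=O)
Why: Riley oxidation, in which C3 is the only methylene both α to the C2 ketone and allylic to C4=C18 and should therefore be oxidised to the ketone, after which dione 23 can enolise only toward C1 and should tautomerise to the diosphenol.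

**Compound list**

1 | 3-methylbut-3-en-1-ol | C=C(C)CCO | starting material
2 | 3-methylbut-3-enal | C=C(C)CC=O | intermediate
3 | (4R)-4-benzyl-3-propanoyl-1,3-oxazolidin-2-one | CCC(=O)N1[C@H](Cc2ccccc2)COC1=O | starting material
4 | dibutylboron (Z)-enolate of 3 | C/C=C(\OB(CCCC)CCCC)N1[C@H](Cc2ccccc2)COC1=O | intermediate (not isolated)
5 | (4R)-4-benzyl-3-[(2R,3S)-3-hydroxy-2,5-dimethylhex-5-enoyl]-1,3-oxazolidin-2-one | C=C(C)C[C@H](O)[C@@H](C)C(=O)N1[C@H](Cc2ccccc2)COC1=O | intermediate
6 | (2R,3S)-3-hydroxy-N-methoxy-N,2,5-trimethylhex-5-enamide | C=C(C)C[C@H](O)[C@@H](C)C(=O)N(C)OC | intermediate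
7 | (2R,3S)-3-[(tert-butyldimethylsilyl)oxy]-N-methoxy-N,2,5-trimethylhex-5-enamide | C=C(C)C[C@H](O[Si](C)(C)C(C)(C)C)[C@@H](C)C(=O)N(C)OC | intermediate
8 | (4R,5S)-5-[(tert-butyldimethylsilyl)oxy]-4,7-dimethylocta-1,7-dien-3-one | C=C(C)C[C@H](O[Si](C)(C)C(C)(C)C)[C@@H](C)C(=O)C=C | intermediate
9 | (5S,6R)-5-[(tert-butyldimethylsilyl)oxy]-3,6-dimethylcyclohex-2-en-1-one | O=C1C=C(C)C[C@H](O[Si](C)(C)C(C)(C)C)[C@H]1C | intermediate
10 | (2-bromoprop-2-en-1-yl)trimethylsilane | C=C(Br)C[Si](C)(C)C | starting material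
11 | lithium bis[3-(trimethylsilyl)prop-1-en-2-yl]cuprate | [Li+].C=C(C[Si](C)(C)C)[Cu-]C(=C)C[Si](C)(C)C | intermediate (not isolated)
12 | lithium (3S,5S,6R)-5-[(tert-butyldimethylsilyl)oxy]-3,6-dimethyl-3-[3-(trimethylsilyl)prop-1-en-2-yl]cyclohex-1-en-1-olate | C[C@@H]1[C@@H](O[Si](C)(C)C(C)(C)C)C[C@](C)(C(=C)C[Si](C)(C)C)C=C1[O-].[Li+] | intermediate (not isolated)
13 | (3S,5S,6R)-5-[(tert-butyldimethylsilyl)oxy]-3,6-dimethyl-3-[3-(trimethylsilyl)prop-1-en-2-yl]cyclohex-1-en-1-yl trifluoromethanesulfonate | C[C@@H]1[C@@H](O[Si](C)(C)C(C)(C)C)C[C@](C)(C(=C)C[Si](C)(C)C)C=C1OS(=O)(=O)C(F)(F)F | intermediate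
14 | tert-butyldimethyl({(1S,2S,5S)-2,3,5-trimethyl-5-[3-(trimethylsilyl)prop-1-en-2-yl]cyclohex-3-en-1-yl}oxy)silane | C[C@@H]1[C@@H](O[Si](C)(C)C(C)(C)C)C[C@](C)(C(=C)C[Si](C)(C)C)C=C1C | intermediate
15 | 1-bromo-4-[(1S,4S,5S)-5-[(tert-butyldimethylsilyl)oxy]-1,3,4-trimethylcyclohex-2-en-1-yl]pent-4-en-2-one | C[C@@H]1[C@@H](O[Si](C)(C)C(C)(C)C)C[C@](C)(C(=C)CC(=O)CBr)C=C1C | intermediate
16 | acrolein (prop-2-enal) | C=CC=O | starting material
17 | 3-[(1R,2S,3S,4aS,8aR)-3-[(tert-butyldimethylsilyl)oxy]-1,2,4a-trimethyl-5-methylidene-7-oxodecahydronaphthalen-1-yl]propanal | C=C1CC(=O)C[C@@H]2[C@@](C)(CCC=O)[C@H](C)[C@@H](O[Si](C)(C)C(C)(C)C)C[C@]12C | intermediate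
18 | methyl (2E)-5-[(1R,2S,3S,4aS,8aR)-3-[(tert-butyldimethylsilyl)oxy]-1,2,4a-trimethyl-5-methylidene-7-oxodecahydronaphthalen-1-yl]pent-2-enoate | C=C1CC(=O)C[C@@H]2[C@@](C)(CC/C=C/C(=O)OC)[C@H](C)[C@@H](O[Si](C)(C)C(C)(C)C)C[C@]12C | intermediate
19 | lithium dienolate of 18 (O2 enolate, C2=C3 and C4=C18) | C=C1C=C([O-])C[C@@H]2[C@@](C)(CC/C=C/C(=O)OC)[C@H](C)[C@@H](O[Si](C)(C)C(C)(C)C)C[C@]12C.[Li+] | intermediate (not isolated)
20 | methyl (3R)-5-[(1R,2S,3S,4aS,8aR)-3-[(tert-butyldimethylsilyl)oxy]-1,2,4a-trimethyl-5-methylidene-7-oxodecahydronaphthalen-1-yl]-3-methylpentanoate | C=C1CC(=O)C[C@@H]2[C@@](C)(CC[C@@H](C)CC(=O)OC)[C@H](C)[C@@H](O[Si](C)(C)C(C)(C)C)C[C@]12C | intermediate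
21 | methyl (3R)-5-[(1R,2S,3S,4aS,8aR)-3-hydroxy-1,2,4a-trimethyl-5-methylidene-7-oxodecahydronaphthalen-1-yl]-3-methylpentanoate | C=C1CC(=O)C[C@@H]2[C@@](C)(CC[C@@H](C)CC(=O)OC)[C@H](C)[C@@H](O)C[C@]12C | intermediate (not isolated)
22 | methyl (3R)-5-[(1R,2S,3S,4aS,8aR)-3-acetoxy-1,2,4a-trimethyl-5-methylidene-7-oxodecahydronaphthalen-1-yl]-3-methylpentanoate | C=C1CC(=O)C[C@@H]2[C@@](C)(CC[C@@H](C)CC(=O)OC)[C@H](C)[C@@H](OC(C)=O)C[C@]12C | intermediate
23 | methyl (3R)-5-[(1R,2S,3S,4aS,8aR)-3-acetoxy-1,2,4a-trimethyl-5-methylidene-6,7-dioxodecahydronaphthalen-1-yl]-3-methylpentanoate | C=C1C(=O)C(=O)C[C@@H]2[C@@](C)(CC[C@@H](C)CC(=O)OC)[C@H](C)[C@@H](OC(C)=O)C[C@]12C | intermediate (not isolated)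
24 | methyl (3R)-5-[(1R,2S,3S,4aS,8aR)-3-acetoxy-7-hydroxy-1,2,4a-trimethyl-5-methylidene-6-oxo-1,2,3,4,4a,5,6,8a-octahydronaphthalen-1-yl]-3-methylpentanoate | C=C1C(=O)C(O)=C[C@@H]2[C@@](C)(CC[C@@H](C)CC(=O)OC)[C@H](C)[C@@H](OC(C)=O)C[C@]12C | target

**Step count and risks**

Total step count: 14. Longest linear sequence: 14 steps (1 to 24).

Steps most likely to fail:

Step 10. Hydrogen transfer to the α-keto radical before ring closure, telomerisation of acrolein, or 1,5-hydrogen transfer within the C9 radical may erode the three-component chain. The fallback separates the two bond formations and sets out from 15. A bromine-atom-transfer radical cyclisation with no hydrogen donor present (CuBr, tris(2-pyridylmethyl)amine, ascorbic acid, MeOH/PhMe, 50 °C) should give the ring-closed C9 tertiary bromide F1. This is used at once in a separate Giese reaction with acrolein ((Me3Si)3SiH, AIBN, PhH, 80 °C) and comes back to the route at 17.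

Step 12. Incomplete masking of the ring ketone (1,2-addition of the Grignard reagent) or poor facial control at C13 may occur. The fallback sets out from 17 and introduces C16 by coupling and C13–H by reduction. A Roskamp reaction (methyl diazoacetate, SnCl2, CH2Cl2) should give the β-keto ester F2. NaH and PhNTf2 should give the (Z)-enol triflate F3, and Me2CuLi at −78 °C the (E)-β-methyl enoate F4. A copper hydride conjugate reduction follows (Cu(OAc)2, the DTBM-SEGPHOS enantiomer chosen for 13R, polymethylhydrosiloxane, t-BuOH); it also hydrosilylates the ring ketone and gives the C2 alcohol F5 after basic work-up. Dess–Martin oxidation of F5 comes back to the route at 20.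

Step 14. Over-oxidation of the diosphenol at C10 or migration of the exocyclic double bond into conjugation may occur under the hot acidic conditions. The fallback sets out from 22. TMSOTf and Et3N should give the conjugated trimethylsilyl dienol ether F6. A Rubottom oxidation with dimethyldioxirane at −40 °C should give the 3-hydroxy-2-ketone F7. Oxidation of this acyloin (Cu(OAc)2, air, MeOH) gives the dione, which tautomerises, and the route is rejoined at 24.

**Further compounds**

F1 | step 10 | ring-closed C9 tertiary bromide (3-silyloxy-1-bromo-1,2,4a-trimethyl-5-methylidene-decahydronaphthalen-7-one; configuration at C9 immaterial) | C=C1CC(=O)C[C@@H]2C(C)(Br)[C@H](C)[C@@H](O[Si](C)(C)C(C)(C)C)C[C@]12C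
F2 | step 12 | methyl 5-[(1R,2S,3S,4aS,8aR)-3-[(tert-butyldimethylsilyl)oxy]-1,2,4a-trimethyl-5-methylidene-7-oxodecahydronaphthalen-1-yl]-3-oxopentanoate | C=C1CC(=O)C[C@@H]2[C@@](C)(CCC(=O)CC(=O)OC)[C@H](C)[C@@H](O[Si](C)(C)C(C)(C)C)C[C@]12C
F3 | step 12 | (Z)-enol triflate of F2 (methyl (2Z)-3-[(trifluoromethanesulfonyl)oxy]pent-2-enoate side chain) | C=C1CC(=O)C[C@@H]2[C@@](C)(CC/C(OS(=O)(=O)C(F)(F)F)=C/C(=O)OC)[C@H](C)[C@@H](O[Si](C)(C)C(C)(C)C)C[C@]12C
F4 | step 12 | methyl (2E)-5-[(1R,2S,3S,4aS,8aR)-3-[(tert-butyldimethylsilyl)oxy]-1,2,4a-trimethyl-5-methylidene-7-oxodecahydronaphthalen-1-yl]-3-methylpent-2-enoate | C=C1CC(=O)C[C@@H]2[C@@](C)(CC/C(C)=C/C(=O)OC)[C@H](C)[C@@H](O[Si](C)(C)C(C)(C)C)C[C@]12C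
F5 | step 12 | C2 alcohol of 20 (mixture of C2 epimers) | C=C1CC(O)C[C@@H]2[C@@](C)(CC[C@@H](C)CC(=O)OC)[C@H](C)[C@@H](O[Si](C)(C)C(C)(C)C)C[C@]12C
F6 | step 14 | trimethylsilyl dienol ether of 22 (C2=C3 and C4=C18) | C=C1C=C(O[Si](C)(C)C)C[C@@H]2[C@@](C)(CC[C@@H](C)CC(=O)OC)[C@H](C)[C@@H](OC(C)=O)C[C@]12C
F7 | step 14 | 3-hydroxy-2-ketone of 22 (C3 configuration immaterial) | C=C1C(O)C(=O)C[C@@H]2[C@@](C)(CC[C@@H](C)CC(=O)OC)[C@H](C)[C@@H](OC(C)=O)C[C@]12C
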